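**Retrosynthetic overview**
1. The last step is a CBS reduction of the C3 ketone; the 14-membered carbocycle is closed just before that by an intramolecular Negishi sp3–sp2 coupling at C8–C9.
2. The key union (step 19 of 22) is a Nozaki–Hiyama–Kishi coupling at C3–C4 between a C13 ε-lactone aldehyde (fragment AB) and a C7 (Z,E)-dihalodiene (fragment C).
3. The α-methylene ε-lactone is the first ring formed: the C16 acid opens a Shi epoxide (C11–C12) in a 7-exo mode, which sets C11 and C12.
4. The lactone precursor comes from a B-alkyl Suzuki coupling (C12–C13) of fragment A with vinyl iodide fragment B; in fragment A, C1 is set by Ir-catalysed allylic alkylation and the acrylate is made by deacetylative methylenation.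
5. Ring order: ε-lactone first, carbocycle second.

Assumption: ring positions are given in cembrane locants (C1 = CH bearing the acrylate carbon C15, C3 = carbinol, C11 = acetoxy carbon, C12 = lactone O-bearing carbon); in these locants the target is 1S,3R,4E,7Z,11R,12S.

**Fragment A**

Step 1
Reactants: 1 but-3-en-1-ol
Product: 2 (but-3-en-1-yloxy)(tert-butyl)diphenylsilane
Conditions: TBDPSCl, imidazole, DMF, rt
Reagents that add atoms: tert-butyl(chloro)diphenylsilane, CC(C)(C)[Si](Cl)(c1ccccc1)c1ccccc1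
Why: Routine silylation of a primary alcohol; the TBDPS ether masks the future C3 oxygen up to step 13.

Step 2
Reactants: 3 (2Z)-but-2-ene-1,4-diol
Product: 4 (2Z)-but-2-ene-1,4-diyl dimethyl dicarbonate
Conditions: ClCO2Me, pyridine, CH2Cl2, 0 °C
Reagents that add atoms: methyl chloroformate, COC(=O)Cl
Why: Double acylation of the diol gives the symmetrical cross-metathesis partner.

Step 3
Reactants: 2 (but-3-en-1-yloxy)(tert-butyl)diphenylsilane; 4 (2Z)-but-2-ene-1,4-diyl dimethyl dicarbonate (3 equiv)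
Product: 5 (2E)-5-[(tert-butyldiphenylsilyl)oxy]pent-2-en-1-yl methyl carbonate
Conditions: second-generation Hoveyda–Grubbs catalyst (3 mol%), CH2Cl2, 40 °C
Reagents that add atoms: none
Why: Olefin cross-metathesis of a terminal alkene with a symmetrical internal alkene gives the linear allylic carbonate under thermodynamic control (E/Z about 10:1); no stereocentre is formed.

Step 4
Reactants: 5 (2E)-5-[(tert-butyldiphenylsilyl)oxy]pent-2-en-1-yl methyl carbonate; 6 methyl 3-oxobutanoate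
Product: 7 methyl (3R)-2-acetyl-5-[(tert-butyldiphenylsilyl)oxy]-3-ethenylpentanoate (both C2 epimers)
Conditions: [Ir(cod)Cl]2 (2 mol%), (Sa,Sc,Sc)-BINOL bis(1-phenylethyl)phosphoramidite (4 mol%), TBD (10 mol%), THF, 35 °C
Reagents that add atoms: none
Why: Iridium-catalysed branched-selective asymmetric allylic alkylation (Helmchen–Hartwig): the β-keto ester attacks the substituted terminus of the chiral π-allyl iridacycle and sets C1 (3R here; the ligand antipode is chosen for this sense and must be confirmed), while the epimeric centre between the carbonyls is destroyed in step 5.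

Step 5
Reactants: 7 methyl (3R)-2-acetyl-5-[(tert-butyldiphenylsilyl)oxy]-3-ethenylpentanoate
Product: 9 methyl (3R)-5-[(tert-butyldiphenylsilyl)oxy]-3-ethenyl-2-methylidenepentanoate (fragment A), via lithium enolate 8 (not isolated)
Conditions: LiN(SiMe3)2, THF, −78 °C; (CH2O)n, −78 °C to rt
Reagents that add atoms: formaldehyde (as paraformaldehyde), C=O
Why: Deacetylative methylenation: aldol addition to formaldehyde, acetyl transfer to the new alkoxide (retro-Claisen) and E1cB loss of acetate give the 2-substituted acrylate; C1 is not enolisable and is untouched.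

**Fragment B**

Step 6
Reactants: 10 pent-3-yn-1-ol
Product: 11 tert-butyldimethyl(pent-3-yn-1-yloxy)silane
Conditions: TBSCl, imidazole, CH2Cl2, rt
Reagents that add atoms: tert-butyl(chloro)dimethylsilane, CC(C)(C)[Si](C)(C)Cl
Why: Silylation keeps the hydroxyl from consuming the zirconium hydride in step 7.

Step 7
Reactants: 11 tert-butyldimethyl(pent-3-yn-1-yloxy)silane
Product: 13 tert-butyl{[(3E)-4-iodopent-3-en-1-yl]oxy}dimethylsilane, via alkenylzirconocene chloride 12 (not isolated)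
Conditions: Cp2Zr(H)Cl (1.5 equiv), THF, rt then 40 °C; I2, 0 °C
Reagents that add atoms: iodine, II
Why: Syn hydrozirconation of the 2-alkyne places Zr (after equilibration) on the carbon next to the methyl group, and iodinolysis with retention gives the E 2-iodoalkene.

Step 8
Reactants: 13 tert-butyl{[(3E)-4-iodopent-3-en-1-yl]oxy}dimethylsilane
Product: 14 (2E)-5-bromo-2-iodopent-2-ene (fragment B)
Conditions: Ph3PBr2, CH2Cl2, 0 °C to rt
Reagents that add atoms: dibromotriphenylphosphorane, BrP(Br)(c1ccccc1)(c1ccccc1)c1ccccc1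
Why: Direct conversion of a primary silyl ether into the bromide through the alkoxyphosphonium salt (Appel-type SN2), leaving the vinyl iodide intact.

**Fragment AB (lactone)**

Step 9
Reactants: 9 methyl (3R)-5-[(tert-butyldiphenylsilyl)oxy]-3-ethenyl-2-methylidenepentanoate; 14 (2E)-5-bromo-2-iodopent-2-ene
Product: 16 methyl (3S,6E)-9-bromo-3-{2-[(tert-butyldiphenylsilyl)oxy]ethyl}-6-methyl-2-methylidenenon-6-enoate, via B-alkyl-9-BBN adduct 15 (not isolated)
Conditions: 9-BBN (1.2 equiv), THF, 0 °C to rt; then 14, Pd(dppf)Cl2 (5 mol%), AsPh3, Cs2CO3, DMF/H2O, rt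
Reagents that add atoms: none
Why: B-alkyl Suzuki–Miyaura coupling: 9-BBN hydroborates the monosubstituted vinyl group in preference to the electron-poor acrylate, and the alkylborane couples with the vinyl iodide with retention of the E geometry while the alkyl bromide is inert; C1 is unchanged (the descriptor becomes S by priority change only).

Step 10
Reactants: 16 methyl (3S,6E)-9-bromo-3-{2-[(tert-butyldiphenylsilyl)oxy]ethyl}-6-methyl-2-methylidenenon-6-enoate
Product: 17 methyl (3S)-5-[(2R,3R)-3-(2-bromoethyl)-2-methyloxiran-2-yl]-3-{2-[(tert-butyldiphenylsilyl)oxy]ethyl}-2-methylidenepentanoate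
Conditions: D-fructose-derived Shi ketone (30 mol%), KHSO5 (as its triple salt), K2CO3, Bu4NHSO4, MeCN/dimethoxymethane, aqueous Na2B4O7 buffer, 0 °C
Reagents that add atoms: potassium peroxymonosulfate, [K+].OOS(=O)(=O)[O-]
Why: Shi asymmetric epoxidation: the chiral dioxirane attacks the only electron-rich (E-trisubstituted) alkene through a spiro transition state to give the (R,R)-epoxide, and the acrylate does not react.

Step 11
Reactants: 17 methyl (3S)-5-[(2R,3R)-3-(2-bromoethyl)-2-methyloxiran-2-yl]-3-{2-[(tert-butyldiphenylsilyl)oxy]ethyl}-2-methylidenepentanoate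
Product: 19 (4S,7S)-7-[(1R)-3-bromo-1-hydroxypropyl]-4-{2-[(tert-butyldiphenylsilyl)oxy]ethyl}-7-methyl-3-methylideneoxepan-2-one, via epoxy acid 18 (not isolated)
Conditions: LiOH, THF/H2O, 0 °C to rt; 1 M HCl to pH 4; then CSA (10 mol%), CH2Cl2, 0 °C to rt
Reagents that add atoms: lithium hydroxide, [Li+].[OH-]
Why: Saponification followed by acid-catalysed 7-exo epoxide opening: the carboxylic acid attacks the tertiary epoxide carbon (Markovnikov) with inversion, which gives 12S, and frees the C11 hydroxyl with retention (11R).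

Step 12
Reactants: 19 (4S,7S)-7-[(1R)-3-bromo-1-hydroxypropyl]-4-{2-[(tert-butyldiphenylsilyl)oxy]ethyl}-7-methyl-3-methylideneoxepan-2-one
Product: 20 (1R)-3-bromo-1-[(2S,5S)-5-{2-[(tert-butyldiphenylsilyl)oxy]ethyl}-2-methyl-6-methylidene-7-oxooxepan-2-yl]propyl acetate
Conditions: Ac2O, pyridine, DMAP (cat.), CH2Cl2, rt
Reagents that add atoms: acetic anhydride, CC(=O)OC(C)=O
Why: DMAP-catalysed acetylation of the only free (secondary) hydroxyl installs the C11 acetate of the target.

Step 13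
Reactants: 20 (1R)-3-bromo-1-[(2S,5S)-5-{2-[(tert-butyldiphenylsilyl)oxy]ethyl}-2-methyl-6-methylidene-7-oxooxepan-2-yl]propyl acetate
Product: 21 (1R)-3-bromo-1-[(2S,5S)-5-(2-hydroxyethyl)-2-methyl-6-methylidene-7-oxooxepan-2-yl]propyl acetate
Conditions: HF·pyridine, pyridine, THF, 0 °C to rt
Reagents that add atoms: none
Why: Buffered fluoride desilylation is compatible with the acetate, the alkyl bromide and the α-methylene lactone.

Step 14
Reactants: 21 (1R)-3-bromo-1-[(2S,5S)-5-(2-hydroxyethyl)-2-methyl-6-methylidene-7-oxooxepan-2-yl]propyl acetate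
Product: 22 (1R)-3-bromo-1-[(2S,5S)-2-methyl-6-methylidene-7-oxo-5-(2-oxoethyl)oxepan-2-yl]propyl acetate (fragment AB)
Conditions: Dess–Martin periodinane, CH2Cl2, rt
Reagents that add atoms: none
Why: Mild Dess–Martin oxidation gives the aldehyde; the stereocentre is β to the carbonyl and cannot epimerise.

**Fragment C**

Step 15
Reactants: 23 but-2-yn-1-ol
Product: 25 (2Z)-3-bromobut-2-en-1-ol, via sodium alkenylalanate 24 (not isolated)
Conditions: NaAlH2(OCH2CH2OMe)2, THF, 0 °C to rt; NBS, −78 °C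
Reagents that add atoms: N-bromosuccinimide, O=C1CCC(=O)N1Br
Why: Hydroxyl-directed trans-hydroalumination gives a five-membered cyclic alanate with Al on C3 cis to the CH2O group, and bromination with retention gives the Z bromoalkene.

Step 16
Reactants: 25 (2Z)-3-bromobut-2-en-1-ol
Product: 26 (2Z)-1,3-dibromobut-2-ene
Conditions: CBr4, PPh3, CH2Cl2, 0 °C
Reagents that add atoms: tetrabromomethane, BrC(Br)(Br)Br
Why: Appel bromination of the primary allylic alcohol without touching the alkene geometry.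

Step 17
Reactants: 26 (2Z)-1,3-dibromobut-2-ene; 27 prop-1-yn-1-ylmagnesium bromide
Product: 28 (2Z)-2-bromohept-2-en-5-yne
Conditions: CuI (10 mol%), THF, 0 °C to rt
Reagents that add atoms: none
Why: Copper-catalysed SN2 coupling of the alkynyl Grignard reagent with the primary allylic bromide; attack is at the α carbon because the γ carbon carries Br and CH3, and the vinyl bromide is inert.

Step 18
Reactants: 28 (2Z)-2-bromohept-2-en-5-yne
Product: 30 (2Z,5E)-2-bromo-6-iodohepta-2,5-diene (fragment C), via alkenylzirconocene chloride 29 (not isolated)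
Conditions: Cp2Zr(H)Cl (1.3 equiv), THF, rt then 40 °C; I2, 0 °C
Reagents that add atoms: iodine, II
Why: Syn hydrozirconation of the methyl-capped alkyne with Zr on the methyl-bearing carbon (about 9:1 after equilibration), then iodinolysis with retention, gives the E vinyl iodide next to the untouched Z vinyl bromide.

**Union and endgame**

Step 19
Reactants: 22 (1R)-3-bromo-1-[(2S,5S)-2-methyl-6-methylidene-7-oxo-5-(2-oxoethyl)oxepan-2-yl]propyl acetate; 30 (2Z,5E)-2-bromo-6-iodohepta-2,5-diene (2 equiv)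
Product: 31 (1R)-3-bromo-1-{(2S,5S)-5-[(3E,6Z)-7-bromo-2-hydroxy-3-methylocta-3,6-dien-1-yl]-2-methyl-6-methylidene-7-oxooxepan-2-yl}propyl acetate (both carbinol epimers)
Conditions: CrCl2 (6 equiv), NiCl2 (1 mol%), DMSO, rt
Reagents that add atoms: none
Why: Nozaki–Hiyama–Kishi coupling: nickel inserts selectively into the vinyl iodide (not the vinyl or alkyl bromide) and the alkenylchromium adds only to the aldehyde with retention of the E geometry; the C3 configuration is not controlled here and is set in step 22.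

Step 20
Reactants: 31 (1R)-3-bromo-1-{(2S,5S)-5-[(3E,6Z)-7-bromo-2-hydroxy-3-methylocta-3,6-dien-1-yl]-2-methyl-6-methylidene-7-oxooxepan-2-yl}propyl acetate
Product: 32 (1R)-3-bromo-1-{(2S,5S)-5-[(3E,6Z)-7-bromo-3-methyl-2-oxoocta-3,6-dien-1-yl]-2-methyl-6-methylidene-7-oxooxepan-2-yl}propyl acetate
Conditions: Dess–Martin periodinane, CH2Cl2, 0 °C
Reagents that add atoms: none
Why: Oxidation of the allylic alcohol converges both epimers to one enone under neutral conditions that do not isomerise the skipped diene.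

Step 21
Reactants: 32 (1R)-3-bromo-1-{(2S,5S)-5-[(3E,6Z)-7-bromo-3-methyl-2-oxoocta-3,6-dien-1-yl]-2-methyl-6-methylidene-7-oxooxepan-2-yl}propyl acetate
Product: 34 (1S,4E,7Z,11R,12S)-11-acetoxy-3-oxocembra-4,7,15(17)-trien-16,12-olide, via alkylzinc bromide 33 (not isolated)
Conditions: Zn dust, LiCl, THF, 50 °C; then slow addition to Pd(OAc)2 (10 mol%), SPhos (20 mol%), THF/NMP, 40 °C, 2 mM
Reagents that add atoms: none
Why: Zinc inserts only into the primary alkyl bromide, and intramolecular Negishi coupling with the Z vinyl bromide under zerovalent palladium catalysis closes the 14-membered ring with retention of the Z geometry; the alkylzinc halide does not add to the enone or esters.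

Step 22
Reactants: 34 (1S,4E,7Z,11R,12S)-11-acetoxy-3-oxocembra-4,7,15(17)-trien-16,12-olide
Product: 35 (1S,3R,4E,7Z,11R,12S)-11-acetoxy-3-hydroxycembra-4,7,15(17)-trien-16,12-olide (target)
Conditions: (S)-2-methyl-CBS-oxazaborolidine (0.3 equiv), catecholborane, toluene, −78 °C
Reagents that add atoms: none
Why: Corey–Bakshi–Shibata reduction: the α-methyl alkenyl group acts as the large substituent and CH2 as the small one, so the (S)-catalyst delivers hydride to give 3R; lactone, acetate and acrylate are inert to catecholborane at −78 °C.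

**Compound list**
1 | but-3-en-1-ol | C=CCCO | starting material
2 | (but-3-en-1-yloxy)(tert-butyl)diphenylsilane | C=CCCO[Si](c1ccccc1)(c1ccccc1)C(C)(C)C | intermediate
3 | (2Z)-but-2-ene-1,4-diol | OC/C=C\CO | starting material
4 | (2Z)-but-2-ene-1,4-diyl dimethyl dicarbonate | COC(=O)OC/C=C\COC(=O)OC | intermediate
5 | (2E)-5-[(tert-butyldiphenylsilyl)oxy]pent-2-en-1-yl methyl carbonate | COC(=O)OC/C=C/CCO[Si](c1ccccc1)(c1ccccc1)C(C)(C)C | intermediate
6 | methyl 3-oxobutanoate | CC(=O)CC(=O)OC | starting material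
7 | methyl (3R)-2-acetyl-5-[(tert-butyldiphenylsilyl)oxy]-3-ethenylpentanoate (both C2 epimers) | C=C[C@H](C(C(C)=O)C(=O)OC)CCO[Si](c1ccccc1)(c1ccccc1)C(C)(C)C | intermediate
8 | lithium enolate of 7 | [Li+].C=C[C@H](C(C(=O)OC)=C(C)[O-])CCO[Si](c1ccccc1)(c1ccccc1)C(C)(C)C | intermediate
9 | methyl (3R)-5-[(tert-butyldiphenylsilyl)oxy]-3-ethenyl-2-methylidenepentanoate (fragment A) | C=C[C@H](C(=C)C(=O)OC)CCO[Si](c1ccccc1)(c1ccccc1)C(C)(C)C | intermediate
10 | pent-3-yn-1-ol | CC#CCCO | starting material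
11 | tert-butyldimethyl(pent-3-yn-1-yloxy)silane | CC#CCCO[Si](C)(C)C(C)(C)C | intermediate
12 | chlorobis(cyclopentadienyl)[(2E)-5-(tert-butyldimethylsilyloxy)pent-2-en-2-yl]zirconium | C/C(=C\CCO[Si](C)(C)C(C)(C)C)[Zr](Cl)(C1C=CC=C1)C1C=CC=C1 | intermediate
13 | tert-butyl{[(3E)-4-iodopent-3-en-1-yl]oxy}dimethylsilane | C/C(I)=C\CCO[Si](C)(C)C(C)(C)C | intermediate
14 | (2E)-5-bromo-2-iodopent-2-ene (fragment B) | C/C(I)=C\CCBr | intermediate
15 | methyl (3S)-3-[2-(9-borabicyclo[3.3.1]nonan-9-yl)ethyl]-5-[(tert-butyldiphenylsilyl)oxy]-2-methylidenepentanoate | COC(=O)C(=C)[C@@H](CCB1C2CCCC1CCC2)CCO[Si](c1ccccc1)(c1ccccc1)C(C)(C)C | intermediate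
16 | methyl (3S,6E)-9-bromo-3-{2-[(tert-butyldiphenylsilyl)oxy]ethyl}-6-methyl-2-methylidenenon-6-enoate | COC(=O)C(=C)[C@@H](CC/C(C)=C/CCBr)CCO[Si](c1ccccc1)(c1ccccc1)C(C)(C)C | intermediate
17 | methyl (3S)-5-[(2R,3R)-3-(2-bromoethyl)-2-methyloxiran-2-yl]-3-{2-[(tert-butyldiphenylsilyl)oxy]ethyl}-2-methylidenepentanoate | COC(=O)C(=C)[C@@H](CC[C@@]1(C)O[C@@H]1CCBr)CCO[Si](c1ccccc1)(c1ccccc1)C(C)(C)C | intermediate
18 | (3S)-5-[(2R,3R)-3-(2-bromoethyl)-2-methyloxiran-2-yl]-3-{2-[(tert-butyldiphenylsilyl)oxy]ethyl}-2-methylidenepentanoic acid | OC(=O)C(=C)[C@@H](CC[C@@]1(C)O[C@@H]1CCBr)CCO[Si](c1ccccc1)(c1ccccc1)C(C)(C)C | intermediate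
19 | (4S,7S)-7-[(1R)-3-bromo-1-hydroxypropyl]-4-{2-[(tert-butyldiphenylsilyl)oxy]ethyl}-7-methyl-3-methylideneoxepan-2-one | C=C1C(=O)O[C@](C)([C@H](O)CCBr)CC[C@H]1CCO[Si](c1ccccc1)(c1ccccc1)C(C)(C)C | intermediate
20 | (1R)-3-bromo-1-[(2S,5S)-5-{2-[(tert-butyldiphenylsilyl)oxy]ethyl}-2-methyl-6-methylidene-7-oxooxepan-2-yl]propyl acetate | C=C1C(=O)O[C@](C)([C@H](OC(C)=O)CCBr)CC[C@H]1CCO[Si](c1ccccc1)(c1ccccc1)C(C)(C)C | intermediate
21 | (1R)-3-bromo-1-[(2S,5S)-5-(2-hydroxyethyl)-2-methyl-6-methylidene-7-oxooxepan-2-yl]propyl acetate | C=C1C(=O)O[C@](C)([C@H](OC(C)=O)CCBr)CC[C@H]1CCO | intermediate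
22 | (1R)-3-bromo-1-[(2S,5S)-2-methyl-6-methylidene-7-oxo-5-(2-oxoethyl)oxepan-2-yl]propyl acetate (fragment AB) | C=C1C(=O)O[C@](C)([C@H](OC(C)=O)CCBr)CC[C@H]1CC=O | intermediate
23 | but-2-yn-1-ol | CC#CCO | starting material
24 | sodium 2,2-bis(2-methoxyethoxy)-3-methyl-2,5-dihydro-1,2-oxaluminol-2-uide | [Na+].CC1=CCO[Al-]1(OCCOC)OCCOC | intermediate
25 | (2Z)-3-bromobut-2-en-1-ol | C/C(Br)=C/CO | intermediate
26 | (2Z)-1,3-dibromobut-2-ene | C/C(Br)=C/CBr | intermediate
27 | prop-1-yn-1-ylmagnesium bromide | CC#C[Mg]Br | starting material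
28 | (2Z)-2-bromohept-2-en-5-yne | C/C(Br)=C/CC#CC | intermediate
29 | chlorobis(cyclopentadienyl)[(2E,5Z)-6-bromohepta-2,5-dien-2-yl]zirconium | C/C(Br)=C/C/C=C(\C)[Zr](Cl)(C1C=CC=C1)C1C=CC=C1 | intermediate
30 | (2Z,5E)-2-bromo-6-iodohepta-2,5-diene (fragment C) | C/C(Br)=C/C/C=C(\C)I | intermediate
31 | (1R)-3-bromo-1-{(2S,5S)-5-[(3E,6Z)-7-bromo-2-hydroxy-3-methylocta-3,6-dien-1-yl]-2-methyl-6-methylidene-7-oxooxepan-2-yl}propyl acetate (both carbinol epimers) | C=C1C(=O)O[C@](C)([C@H](OC(C)=O)CCBr)CC[C@H]1CC(O)/C(C)=C/C/C=C(\Br)C | intermediate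
32 | (1R)-3-bromo-1-{(2S,5S)-5-[(3E,6Z)-7-bromo-3-methyl-2-oxoocta-3,6-dien-1-yl]-2-methyl-6-methylidene-7-oxooxepan-2-yl}propyl acetate | C=C1C(=O)O[C@](C)([C@H](OC(C)=O)CCBr)CC[C@H]1CC(=O)/C(C)=C/C/C=C(\Br)C | intermediate
33 | alkylzinc bromide from 32 (ZnBr in place of the primary Br) | C=C1C(=O)O[C@](C)([C@H](OC(C)=O)CC[Zn]Br)CC[C@H]1CC(=O)/C(C)=C/C/C=C(\Br)C | intermediate
34 | (1S,4E,7Z,11R,12S)-11-acetoxy-3-oxocembra-4,7,15(17)-trien-16,12-olide | C=C1C(=O)O[C@@]2(C)CC[C@H]1CC(=O)/C(C)=C/C/C=C(/C)CC[C@H]2OC(C)=O | intermediate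
35 | (1S,3R,4E,7Z,11R,12S)-11-acetoxy-3-hydroxycembra-4,7,15(17)-trien-16,12-olide | C=C1C(=O)O[C@@]2(C)CC[C@H]1C[C@@H](O)/C(C)=C/C/C=C(/C)CC[C@H]2OC(C)=O | target

**Step count**
Total: 22 steps. Longest linear sequence: 14 steps (1, 3, 4, 5, 9, 10, 11, 12, 13, 14, 19, 20, 21, 22).

**Steps most likely to fail, with fallbacks**

Step 11 (7-exo lactonisation at the tertiary epoxide carbon; Meinwald rearrangement or 8-endo attack may compete). The fallback sets out from epoxy acid 18 and rejoins at 20. The C12–O bond is made by acylation instead of epoxide opening. Acid 18 is hydrolysed at the tertiary epoxide carbon (HClO4, THF/H2O, inversion at C12) to (3S,6S,7R)-9-bromo-3-{2-[(tert-butyldiphenylsilyl)oxy]ethyl}-6,7-dihydroxy-6-methyl-2-methylidenenonanoic acid F1. The secondary hydroxyl is acetylated (Ac2O, pyridine) to give the 7-acetoxy-6-hydroxy acid F2. F2 is then lactonised through its tertiary hydroxyl (Shiina conditions: 2-methyl-6-nitrobenzoic anhydride, DMAP, Et3N, high dilution) to give 20 with retention at C12.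

Step 21 (intramolecular Negishi macrocyclisation in the presence of the enone). The fallback sets out from 20 and 28 and rejoins at 34; the order of the two C–C bonds is reversed. Bromide 20 is converted (Zn dust, LiCl) into the alkylzinc bromide F3 and coupled intermolecularly (Pd(OAc)2, SPhos) with the vinyl bromide of enyne 28 to give the enyne lactone F4. HF·pyridine gives the primary alcohol F5, and Dess–Martin oxidation gives the ynal F6. The ring is then closed at C3–C4 by a nickel-catalysed reductive alkyne–aldehyde macrocyclisation (Ni(cod)2, PBu3, Et3B, high dilution; syn addition with C–C bond formation at the methyl-bearing alkyne carbon), giving the macrocyclic allylic alcohol F7 as both C3 epimers. Dess–Martin periodinane oxidises F7 to 34. The α-methylene lactone is a possible competing π-acceptor for nickel in this closure.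

Step 22 (reagent control may not override the conformational bias of the macrocyclic enone). The fallback sets out from 34 and rejoins at 35. Enone 34 is reduced under substrate control (NaBH4, CeCl3, MeOH, −78 °C; Luche), and the wrong epimer, the (3S)-alcohol F8, is separated. F8 is inverted by Mitsunobu esterification (chloroacetic acid, PPh3, DIAD) to the (3R)-chloroacetate F9. Thiourea/NaHCO3 in EtOH removes the chloroacetyl group without touching the C11 acetate and gives 35.

**Further compounds**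
F1 | step 11 | (3S,6S,7R)-9-bromo-3-{2-[(tert-butyldiphenylsilyl)oxy]ethyl}-6,7-dihydroxy-6-methyl-2-methylidenenonanoic acid | OC(=O)C(=C)[C@@H](CC[C@](C)(O)[C@H](O)CCBr)CCO[Si](c1ccccc1)(c1ccccc1)C(C)(C)C
F2 | step 11 | (3S,6S,7R)-7-acetoxy-9-bromo-3-{2-[(tert-butyldiphenylsilyl)oxy]ethyl}-6-hydroxy-6-methyl-2-methylidenenonanoic acid | OC(=O)C(=C)[C@@H](CC[C@](C)(O)[C@H](OC(C)=O)CCBr)CCO[Si](c1ccccc1)(c1ccccc1)C(C)(C)C
F3 | step 21 | alkylzinc bromide from 20 (ZnBr in place of Br) | C=C1C(=O)O[C@](C)([C@H](OC(C)=O)CC[Zn]Br)CC[C@H]1CCO[Si](c1ccccc1)(c1ccccc1)C(C)(C)C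
F4 | step 21 | (1R,4Z)-1-[(2S,5S)-5-{2-[(tert-butyldiphenylsilyl)oxy]ethyl}-2-methyl-6-methylidene-7-oxooxepan-2-yl]-4-methylnon-4-en-7-yn-1-yl acetate | C=C1C(=O)O[C@](C)([C@H](OC(C)=O)CC/C(C)=C\CC#CC)CC[C@H]1CCO[Si](c1ccccc1)(c1ccccc1)C(C)(C)C
F5 | step 21 | (1R,4Z)-1-[(2S,5S)-5-(2-hydroxyethyl)-2-methyl-6-methylidene-7-oxooxepan-2-yl]-4-methylnon-4-en-7-yn-1-yl acetate | C=C1C(=O)O[C@](C)([C@H](OC(C)=O)CC/C(C)=C\CC#CC)CC[C@H]1CCO
F6 | step 21 | (1R,4Z)-4-methyl-1-[(2S,5S)-2-methyl-6-methylidene-7-oxo-5-(2-oxoethyl)oxepan-2-yl]non-4-en-7-yn-1-yl acetate | C=C1C(=O)O[C@](C)([C@H](OC(C)=O)CC/C(C)=C\CC#CC)CC[C@H]1CC=O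
F7 | step 21 | (1S,4E,7Z,11R,12S)-11-acetoxy-3-hydroxycembra-4,7,15(17)-trien-16,12-olide as both C3 epimers | C=C1C(=O)O[C@@]2(C)CC[C@H]1CC(O)/C(C)=C/C/C=C(/C)CC[C@H]2OC(C)=O
F8 | step 22 | (1S,3S,4E,7Z,11R,12S)-11-acetoxy-3-hydroxycembra-4,7,15(17)-trien-16,12-olide | C=C1C(=O)O[C@@]2(C)CC[C@H]1C[C@H](O)/C(C)=C/C/C=C(/C)CC[C@H]2OC(C)=O
F9 | step 22 | (1S,3R,4E,7Z,11R,12S)-11-acetoxy-3-(chloroacetoxy)cembra-4,7,15(17)-trien-16,12-olide | C=C1C(=O)O[C@@]2(C)CC[C@H]1C[C@@H](OC(=O)CCl)/C(C)=C/C/C=C(/C)CC[C@H]2OC(C)=O
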